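I started from amounts. Q, the catalyst, stood at 8.8 mM against 0.44 M of the substrate E in Monday's, Tuesday's and Thursday's, so I counted the product Z in turnovers. The turnover number N, moles of Z made per mole of Q charged, reaches 50.0 at full conversion of E in these flasks.

all flasks: Q 8.8 mM
- south-east: E 0.22 M; G 0.462 M; temperature 20 °C; run made earlier
- north-east: E 0.88 M; G 0.462 M; temperature 38 °C; run made earlier
- south-west: E 0.44 M; G 0.92 M; temperature 20 °C; run made earlier
- Tuesday's: E 0.44 M; G 0.462 M; temperature 50 °C; time 6.0 h
- Thursday's: E 0.44 M; G 0.462 M; at 25 °C until 3.0 h, from then on at 50 °C; time 6.0 h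
- Monday's: E 0.44 M; G 0.462 M; temperature 25 °C; time 6.0 h

| run | time / h | Z / % | E / % |
|---|---|---|---|
| south-east | 4.00 | 1.0 | 96.9 |
| south-east | 12.0 | 6.1 | 91.3 |
| south-east | 20.0 | 11.8 | 86.4 |
| south-east | 40.0 | 24.3 | 73.3 |
| north-east | 1.50 | 2.6 | 97.9 |
| north-east | 5.00 | 7.0 | 93.3 |
| north-east | 10.0 | 13.9 | 85.9 |
| north-east | 15.0 | 21.0 | 79.1 |
| south-west | 4.00 | 1.6 | 98.4 |
| south-west | 12.0 | 3.4 | 95.7 |
| south-west | 20.0 | 6.1 | 93.2 |
| south-west | 40.0 | 13.0 | 85.5 |

(standard deviation of a reading: 0.5 percentage points)

1. the flask with the highest amount of Z, in percent of the E charged ("all alike" if they lie within 1.5 percentage points) (Tuesday's / Thursday's / Monday's / all alike)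
2. final Z, as a percentage of the E charged, in Tuesday's
3. final Z, as a percentage of the E charged, in Thursday's
4. final Z, as a percentage of the E charged, in Monday's

The percentages mislead at first. The south-east run ended at 24.3% and the south-west run at 13.0%, but their charges of E were 0.22 M and 0.44 M, so N was 6.08 and 6.50. The reagent G differed too, yet N stayed within the scatter, so I reckoned in turnovers per hour and let temperature carry the change.

Between its last two readings the south-east run made 0.156 /h at 20 °C, and the north-east run made 1.40 /h at 38 °C. The same factor per degree, carried on to 50 °C, gives 6.04 /h, which I took as a ceiling.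

So I put Tuesday's between 16.8% and 72.5%. Thursday's has the hot bath for half of its time, so I put it near half of Tuesday's. Monday's I put near 3.45%, carrying the same factor per degree from 20 °C to 25 °C.

The forecast gave 58% for Tuesday's, 30.5% for Thursday's and 2.9% for Monday's, calling the first “an extrapolation, and Q might die at 50 °C”.

Tuesday's gave 48.2%, Thursday's 27.1% and Monday's 3.16%.

    G + Q → D (k = 0.0210 /M/s, Ea = 59.0 kJ/mol)
    D → J + L (k = 0.00360 /s, Ea = 89.0 kJ/mol)
    E + L → X (k = 0.0160 /M/s, Ea = 47.0 kJ/mol)
    X → Q + Z (k = 0.00370 /s, Ea = 98.0 kJ/mol)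
    (constants at 50 °C)

At 6.00 h Tuesday's held 19.2% of its catalyst as free Q, with 27.3% as D, 27.1% as L and 26.5% as X. Its Z is N = 24.1 of the 50.0 on offer, or 4.02 /h on average, which is faster than the north-east run. The neighbour of Tuesday's with 1.1 M of E reached 22.4%, which is N = 28.0.

Readings and results are simulated on assumed constants; the scatter is artificial.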